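**Retrosynthetic overview**
1. Ring C (the pyranone) is closed last: piscerythrinetin ⇐ enaminone of a tris-MOM deoxybenzoin; C2 comes from DMF-DMA and the O1–C2 bond forms by addition–elimination once the ortho phenol is unmasked.
2. Deoxybenzoin ⇐ β-keto ester ⇐ β-hydroxy ester: the C3–C4 bond is made by an intermolecular aldol addition of the lithium enolate of methyl (3,4-dimethoxy-5-prenylphenyl)acetate to 2,4,6-tris(methoxymethoxy)benzaldehyde, followed by oxidation and dealkoxycarbonylation.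
3. Ring A aldehyde ⇐ phloroglucinol (tris-MOM ether, ortho-lithiation, DMF).
4. Ring B ester ⇐ methyl homovanillate (O-allylation, aromatic Claisen rearrangement, O-methylation, cross-metathesis of allyl to prenyl).
5. Rings A and B are bought as aromatics; ring C is the only ring formed, in the final step.

Assumption: the target has no stereocentre and no E/Z-defined alkene (the prenyl double bond carries two identical methyl groups), so "single enantiomer" means the one achiral compound and no stereocontrol is required.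

**Step 1**
Reactants: 1 phloroglucinol (benzene-1,3,5-triol)
Product: 2 1,3,5-tris(methoxymethoxy)benzene
Conditions: NaH (3.6 equiv), MOMCl (3.6 equiv), DMF, 0 °C to rt, 12 h
Reagents that add atoms: chloromethyl methyl ether (MOMCl), COCCl
Why: Williamson-type O-alkylation of the three equivalent phenoxides by the highly SN2-reactive chloromethyl ether gives the symmetric tris-acetal.

**Step 2**
Reactants: 2 1,3,5-tris(methoxymethoxy)benzene
Product: 5 2,4,6-tris(methoxymethoxy)benzaldehyde, via aryllithium 3 (not isolated), via lithium hemiaminal alkoxide 4 (not isolated)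
Conditions: n-BuLi (1.2 equiv), TMEDA, THF, 0 °C, 1 h; DMF (2 equiv), 0 °C to rt; H2O
Reagents that add atoms: N,N-dimethylformamide (DMF), CN(C)C=O
Why: Directed ortho-metalation at a ring CH flanked by two chelating OMOM groups (all three positions are equivalent), then formylation of the aryllithium with DMF, gives a single aldehyde.

**Step 3**
Reactants: 6 methyl homovanillate [methyl 2-(4-hydroxy-3-methoxyphenyl)acetate]
Product: 7 methyl 2-[4-(allyloxy)-3-methoxyphenyl]acetate
Conditions: allyl bromide (1.3 equiv), K2CO3 (2 equiv), acetone, reflux, 6 h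
Reagents that add atoms: allyl bromide, C=CCBr
Why: Williamson ether synthesis; K2CO3 deprotonates only the phenol, so the ester α-CH2 is not alkylated.

**Step 4**
Reactants: 7 methyl 2-[4-(allyloxy)-3-methoxyphenyl]acetate
Product: 9 methyl 2-(3-allyl-4-hydroxy-5-methoxyphenyl)acetate, via ortho-dienone 8 (not isolated)
Conditions: N,N-diethylaniline, 195 °C, Ar, 4 h
Reagents that add atoms: none
Why: Aromatic Claisen ([3,3]-sigmatropic) rearrangement delivers the allyl group to the only unsubstituted ortho position, and tautomerisation of the dienone restores the phenol.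

**Step 5**
Reactants: 9 methyl 2-(3-allyl-4-hydroxy-5-methoxyphenyl)acetate
Product: 10 methyl 2-(3-allyl-4,5-dimethoxyphenyl)acetate
Conditions: MeI (2 equiv), K2CO3 (2 equiv), acetone, reflux, 8 h
Reagents that add atoms: iodomethane, CI
Why: Williamson O-methylation of the phenoxide fixes the 3,4-dimethoxy pattern of ring B.

**Step 6**
Reactants: 10 methyl 2-(3-allyl-4,5-dimethoxyphenyl)acetate
Product: 11 methyl 2-[3,4-dimethoxy-5-(3-methylbut-2-en-1-yl)phenyl]acetate
Conditions: 2-methyl-2-butene (large excess), second-generation Grubbs catalyst RuCl2(=CHPh)(PCy3)(H2IMes) (3 mol %), CH2Cl2, 40 °C (sealed), 12 h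
Reagents that add atoms: 2-methyl-2-butene, CC=C(C)C
Why: Olefin cross-metathesis of the terminal allyl alkene with excess 2-methyl-2-butene installs the isopropylidene terminus with loss of propene, and no E/Z issue arises.

**Step 7**
Reactants: 11 methyl 2-[3,4-dimethoxy-5-(3-methylbut-2-en-1-yl)phenyl]acetate; 5 2,4,6-tris(methoxymethoxy)benzaldehyde
Product: 14 methyl 3-hydroxy-2-[3,4-dimethoxy-5-(3-methylbut-2-en-1-yl)phenyl]-3-[2,4,6-tris(methoxymethoxy)phenyl]propanoate (racemic syn/anti mixture), via lithium enolate 12 (not isolated), via lithium aldolate 13 (not isolated)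
Conditions: LiN(i-Pr)2 (1.15 equiv), THF, −78 °C, 45 min; 5 in THF, −78 °C, 1 h; sat. aq NH4Cl at −78 °C
Reagents that add atoms: none
Why: Intermolecular aldol addition of a preformed lithium ester enolate to a non-enolisable aldehyde forms the future C3–C4 bond; the two new stereocentres need no control because steps 8 and 9 erase them.

**Step 8**
Reactants: 14 methyl 3-hydroxy-2-[3,4-dimethoxy-5-(3-methylbut-2-en-1-yl)phenyl]-3-[2,4,6-tris(methoxymethoxy)phenyl]propanoate
Product: 15 methyl 2-[3,4-dimethoxy-5-(3-methylbut-2-en-1-yl)phenyl]-3-oxo-3-[2,4,6-tris(methoxymethoxy)phenyl]propanoate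
Conditions: Dess–Martin periodinane (1.5 equiv), pyridine (3 equiv), CH2Cl2, 0 °C to rt, 2 h
Reagents that add atoms: none
Why: Buffered Dess–Martin oxidation converts the secondary benzylic alcohol to the ketone under near-neutral conditions that leave the MOM acetals and the prenyl alkene untouched.

**Step 9**
Reactants: 15 methyl 2-[3,4-dimethoxy-5-(3-methylbut-2-en-1-yl)phenyl]-3-oxo-3-[2,4,6-tris(methoxymethoxy)phenyl]propanoate
Product: 17 2-[3,4-dimethoxy-5-(3-methylbut-2-en-1-yl)phenyl]-1-[2,4,6-tris(methoxymethoxy)phenyl]ethan-1-one, via lithium keto carboxylate 16 (not isolated)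
Conditions: LiCl (3 equiv), H2O (3 equiv), DMSO, 130 °C, 3 h
Reagents that add atoms: none
Why: Krapcho dealkoxycarbonylation (chloride SN2 at the ester methyl, then loss of CO2 from the β-keto carboxylate) gives the deoxybenzoin without acid or strong base.

**Step 10**
Reactants: 17 2-[3,4-dimethoxy-5-(3-methylbut-2-en-1-yl)phenyl]-1-[2,4,6-tris(methoxymethoxy)phenyl]ethan-1-one
Product: 18 (E)-3-(dimethylamino)-2-[3,4-dimethoxy-5-(3-methylbut-2-en-1-yl)phenyl]-1-[2,4,6-tris(methoxymethoxy)phenyl]prop-2-en-1-one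
Conditions: DMF-DMA (5 equiv), toluene, 100 °C, 8 h
Reagents that add atoms: N,N-dimethylformamide dimethyl acetal (DMF-DMA), COC(OC)N(C)C
Why: Condensation of the doubly activated benzylic CH2 with the amide acetal (enaminone formation) installs the future C2; the alkene geometry is lost on ring closure and does not matter.

**Step 11**
Reactants: 18 (E)-3-(dimethylamino)-2-[3,4-dimethoxy-5-(3-methylbut-2-en-1-yl)phenyl]-1-[2,4,6-tris(methoxymethoxy)phenyl]prop-2-en-1-one
Product: 20 piscerythrinetin [5,7-dihydroxy-3-[3,4-dimethoxy-5-(3-methylbut-2-en-1-yl)phenyl]-4H-chromen-4-one], via bis-MOM isoflavone 19 (not isolated)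
Conditions: HCl (3 M in MeOH), 50 °C, 2–3 h
Reagents that add atoms: none
Why: Acid-catalysed acetal exchange frees the ortho phenol, which closes ring C by conjugate addition–elimination of dimethylamine, and the remaining MOM ethers are then cleaved; the prenyl group has no adjacent free OH to cyclise onto, and the product is achiral.

**Compound list**
1 | phloroglucinol (benzene-1,3,5-triol) | Oc1cc(O)cc(O)c1 | starting material
2 | 1,3,5-tris(methoxymethoxy)benzene | COCOc1cc(OCOC)cc(OCOC)c1 | intermediate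
3 | 2,4,6-tris(methoxymethoxy)phenyllithium (aryllithium; not isolated) | [Li]c1c(OCOC)cc(OCOC)cc1OCOC | intermediate
4 | lithium (dimethylamino)[2,4,6-tris(methoxymethoxy)phenyl]methanolate (hemiaminal alkoxide; not isolated) | CN(C)C([O-])c1c(OCOC)cc(OCOC)cc1OCOC.[Li+] | intermediate
5 | 2,4,6-tris(methoxymethoxy)benzaldehyde | O=Cc1c(OCOC)cc(OCOC)cc1OCOC | intermediate
6 | methyl homovanillate [methyl 2-(4-hydroxy-3-methoxyphenyl)acetate] | COC(=O)Cc1ccc(O)c(OC)c1 | starting material
7 | methyl 2-[4-(allyloxy)-3-methoxyphenyl]acetate | COC(=O)Cc1ccc(OCC=C)c(OC)c1 | intermediate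
8 | methyl 2-(3-allyl-5-methoxy-4-oxocyclohexa-1,5-dien-1-yl)acetate (racemic ortho-dienone; not isolated) | COC(=O)CC1=CC(CC=C)C(=O)C(OC)=C1 | intermediate
9 | methyl 2-(3-allyl-4-hydroxy-5-methoxyphenyl)acetate | COC(=O)Cc1cc(CC=C)c(O)c(OC)c1 | intermediate
10 | methyl 2-(3-allyl-4,5-dimethoxyphenyl)acetate | COC(=O)Cc1cc(CC=C)c(OC)c(OC)c1 | intermediate
11 | methyl 2-[3,4-dimethoxy-5-(3-methylbut-2-en-1-yl)phenyl]acetate | COC(=O)Cc1cc(CC=C(C)C)c(OC)c(OC)c1 | intermediate
12 | lithium enolate of 11 (not isolated) | COC([O-])=Cc1cc(CC=C(C)C)c(OC)c(OC)c1.[Li+] | intermediate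
13 | lithium aldolate of 14 (racemic diastereomer mixture; not isolated) | COC(=O)C(c1cc(CC=C(C)C)c(OC)c(OC)c1)C([O-])c1c(OCOC)cc(OCOC)cc1OCOC.[Li+] | intermediate
14 | methyl 3-hydroxy-2-[3,4-dimethoxy-5-(3-methylbut-2-en-1-yl)phenyl]-3-[2,4,6-tris(methoxymethoxy)phenyl]propanoate (racemic syn/anti mixture) | COC(=O)C(c1cc(CC=C(C)C)c(OC)c(OC)c1)C(O)c1c(OCOC)cc(OCOC)cc1OCOC | intermediate
15 | methyl 2-[3,4-dimethoxy-5-(3-methylbut-2-en-1-yl)phenyl]-3-oxo-3-[2,4,6-tris(methoxymethoxy)phenyl]propanoate (racemic) | COC(=O)C(c1cc(CC=C(C)C)c(OC)c(OC)c1)C(=O)c1c(OCOC)cc(OCOC)cc1OCOC | intermediate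
16 | lithium 2-[3,4-dimethoxy-5-(3-methylbut-2-en-1-yl)phenyl]-3-oxo-3-[2,4,6-tris(methoxymethoxy)phenyl]propanoate (not isolated) | [Li+].[O-]C(=O)C(c1cc(CC=C(C)C)c(OC)c(OC)c1)C(=O)c1c(OCOC)cc(OCOC)cc1OCOC | intermediate
17 | 2-[3,4-dimethoxy-5-(3-methylbut-2-en-1-yl)phenyl]-1-[2,4,6-tris(methoxymethoxy)phenyl]ethan-1-one | O=C(Cc1cc(CC=C(C)C)c(OC)c(OC)c1)c1c(OCOC)cc(OCOC)cc1OCOC | intermediate
18 | (E)-3-(dimethylamino)-2-[3,4-dimethoxy-5-(3-methylbut-2-en-1-yl)phenyl]-1-[2,4,6-tris(methoxymethoxy)phenyl]prop-2-en-1-one | CN(C)/C=C(\c1cc(CC=C(C)C)c(OC)c(OC)c1)C(=O)c1c(OCOC)cc(OCOC)cc1OCOC | intermediate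
19 | 3-[3,4-dimethoxy-5-(3-methylbut-2-en-1-yl)phenyl]-5,7-bis(methoxymethoxy)-4H-chromen-4-one (not isolated) | COCOc1cc(OCOC)c2c(c1)occ(-c1cc(CC=C(C)C)c(OC)c(OC)c1)c2=O | intermediate
20 | piscerythrinetin [5,7-dihydroxy-3-[3,4-dimethoxy-5-(3-methylbut-2-en-1-yl)phenyl]-4H-chromen-4-one] | COc1cc(-c2coc3cc(O)cc(O)c3c2=O)cc(CC=C(C)C)c1OC | target

**Totals**
Total step count: 11 (steps 1–2 for ring A, steps 3–6 for ring B, steps 7–11 after union).
Longest linear sequence: 9 steps (6 → 20, steps 3–11).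

**Three steps most likely to fail**

Step 7 (aldol). The aldehyde is electron-rich and di-ortho-substituted, and carbinol 14 can undergo retro-aldol on warming or acid-promoted dehydration on silica. The fallback sets out from 2 and 11 and comes back at 15. Compound 2 is lithiated as in step 2 (aryllithium 3) and quenched with CO2, acidifying only to pH 4–5 with NaH2PO4, to give 2,4,6-tris(methoxymethoxy)benzoic acid F1. This is activated with 1,1'-carbonyldiimidazole in THF to (1H-imidazol-1-yl)[2,4,6-tris(methoxymethoxy)phenyl]methanone F2. F2 is added to 2.2 equiv of enolate 12 (from 11 and LiN(i-Pr)2, THF, −78 °C to 0 °C). This crossed Claisen-type C-acylation gives β-keto ester 15 directly and bypasses both 14 and step 8.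

Step 9 (Krapcho). Hot chloride in DMSO may partly cleave the MOM ethers ortho and para to the ketone or cause retro-Claisen cleavage. The fallback sets out from 14 and comes back at 20. LiAlH4 in THF at 0 °C reduces the ester to 2-[3,4-dimethoxy-5-(3-methylbut-2-en-1-yl)phenyl]-1-[2,4,6-tris(methoxymethoxy)phenyl]propane-1,3-diol F3. Double oxidation with Dess–Martin periodinane (3 equiv, pyridine, CH2Cl2) gives 2-[3,4-dimethoxy-5-(3-methylbut-2-en-1-yl)phenyl]-3-oxo-3-[2,4,6-tris(methoxymethoxy)phenyl]propanal F4, which exists mainly as its enol. Treatment with 3 M HCl in MeOH at 50 °C removes the MOM groups and closes ring C by hemiacetal formation and dehydration to give 20, so no decarboxylation or enaminone step is needed.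

Step 11 (global deprotection and ring closure). Three MOM ethers must be cleaved in acid while the prenyl alkene is present, and forcing conditions could add HCl or methanol across it. The fallback sets out from 10 and comes back at 20; it carries the acid-inert allyl group through the acid step and forms the prenyl alkene last. Ester 10 is taken through the same operations as 11:
- aldol with 5 to methyl 2-(3-allyl-4,5-dimethoxyphenyl)-3-hydroxy-3-[2,4,6-tris(methoxymethoxy)phenyl]propanoate F5;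
- Dess–Martin oxidation to methyl 2-(3-allyl-4,5-dimethoxyphenyl)-3-oxo-3-[2,4,6-tris(methoxymethoxy)phenyl]propanoate F6;
- LiCl/H2O/DMSO to 2-(3-allyl-4,5-dimethoxyphenyl)-1-[2,4,6-tris(methoxymethoxy)phenyl]ethan-1-one F7;
- DMF-DMA to (E)-2-(3-allyl-4,5-dimethoxyphenyl)-3-(dimethylamino)-1-[2,4,6-tris(methoxymethoxy)phenyl]prop-2-en-1-one F8;
- 3 M HCl in MeOH to 3-(3-allyl-4,5-dimethoxyphenyl)-5,7-dihydroxy-4H-chromen-4-one F9.

Cross-metathesis of F9 with excess 2-methyl-2-butene (second-generation Grubbs catalyst RuCl2(=CHPh)(PCy3)(H2IMes), CH2Cl2, 40 °C), which tolerates free phenols, then gives 20.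

**Further compounds**
F1 | step 7 | 2,4,6-tris(methoxymethoxy)benzoic acid | OC(=O)c1c(OCOC)cc(OCOC)cc1OCOC
F2 | step 7 | (1H-imidazol-1-yl)[2,4,6-tris(methoxymethoxy)phenyl]methanone | O=C(c1c(OCOC)cc(OCOC)cc1OCOC)n1ccnc1
F3 | step 9 | 2-[3,4-dimethoxy-5-(3-methylbut-2-en-1-yl)phenyl]-1-[2,4,6-tris(methoxymethoxy)phenyl]propane-1,3-diol (racemic diastereomer mixture) | OCC(c1cc(CC=C(C)C)c(OC)c(OC)c1)C(O)c1c(OCOC)cc(OCOC)cc1OCOC
F4 | step 9 | 2-[3,4-dimethoxy-5-(3-methylbut-2-en-1-yl)phenyl]-3-oxo-3-[2,4,6-tris(methoxymethoxy)phenyl]propanal | O=CC(c1cc(CC=C(C)C)c(OC)c(OC)c1)C(=O)c1c(OCOC)cc(OCOC)cc1OCOC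
F5 | step 11 | methyl 2-(3-allyl-4,5-dimethoxyphenyl)-3-hydroxy-3-[2,4,6-tris(methoxymethoxy)phenyl]propanoate (racemic syn/anti mixture) | COC(=O)C(c1cc(CC=C)c(OC)c(OC)c1)C(O)c1c(OCOC)cc(OCOC)cc1OCOC
F6 | step 11 | methyl 2-(3-allyl-4,5-dimethoxyphenyl)-3-oxo-3-[2,4,6-tris(methoxymethoxy)phenyl]propanoate | COC(=O)C(c1cc(CC=C)c(OC)c(OC)c1)C(=O)c1c(OCOC)cc(OCOC)cc1OCOC
F7 | step 11 | 2-(3-allyl-4,5-dimethoxyphenyl)-1-[2,4,6-tris(methoxymethoxy)phenyl]ethan-1-one | O=C(Cc1cc(CC=C)c(OC)c(OC)c1)c1c(OCOC)cc(OCOC)cc1OCOC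
F8 | step 11 | (E)-2-(3-allyl-4,5-dimethoxyphenyl)-3-(dimethylamino)-1-[2,4,6-tris(methoxymethoxy)phenyl]prop-2-en-1-one | CN(C)/C=C(\c1cc(CC=C)c(OC)c(OC)c1)C(=O)c1c(OCOC)cc(OCOC)cc1OCOC
F9 | step 11 | 3-(3-allyl-4,5-dimethoxyphenyl)-5,7-dihydroxy-4H-chromen-4-one | COc1cc(-c2coc3cc(O)cc(O)c3c2=O)cc(CC=C)c1OC
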